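(The runs were computed for an exercise.)

If a catalyst showed no preference between mirror substrates, the left-handed product would take a share of 0.5 of whatever coupled, and I used that as the zero of my scale.

common to all: catalyst 30 mM
- north-west: left-handed substrate 0.20 M; right-handed substrate 0.20 M; coupling partner 0.40 M; run made earlier
- north: left-handed substrate 0.10 M; right-handed substrate 0.10 M; coupling partner 0.40 M; run made earlier
- south: left-handed substrate 0.40 M; right-handed substrate 0.40 M; coupling partner 0.40 M; run made earlier
- alpha: left-handed substrate 0.20 M; right-handed substrate 0.20 M; coupling partner 0.400 M; everything together in a closed stirred flask, run for 2.0 h; time 2.0 h
- eta: left-handed substrate 0.20 M; right-handed substrate 0.20 M; coupling partner 0.400 M; one stirred flow tank at steady state, fed with the mixture as stated, mean residence time 2.0 h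
- epsilon: left-handed substrate 0.20 M; right-handed substrate 0.20 M; coupling partner 0.400 M (fed, over 1.60 h); a stirred flask in which coupling partner is dosed at a steady rate over 1.60 h without added volume, worked up at 2.0 h; time 2.0 h
- delta: left-handed substrate 0.20 M; right-handed substrate 0.20 M; coupling partner 0.400 M; plug flow through a tube for 2.0 h, no back-mixing; time 2.0 h

| run | time / min | left-handed product / % | left-handed substrate / % |
|---|---|---|---|
| north-west | 15.0 | 17.9 | 35.4 |
| north-west | 40.0 | 22.7 | 34.2 |
| north-west | 80.0 | 23.5 | 32.1 |
| north-west | 120 | 24.4 | 32.9 |
| north | 8.00 | 14.5 | 36.5 |
| north | 20.0 | 20.8 | 33.9 |
| north | 40.0 | 26.2 | 30.7 |
| north | 90.0 | 28.3 | 28.9 |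
| south | 12.0 | 13.5 | 38.5 |
| south | 30.0 | 16.3 | 38.3 |
| south | 60.0 | 16.3 | 37.5 |
| south | 90.0 | 17.3 | 37.5 |

(standard deviation of a reading: 0.5 percentage points)

- catalyst is single-handed; left-handed substrate and right-handed substrate are mirror images of each other, charged as a racemate, each of them at the stated concentration
- the stated concentrations are those of everything mixed, before any reaction; amounts are the same in each set-up
- the analysis behind the earlier runs scatters by 0.5 percentage points, standard deviation
- the feed brings no volume worth counting
- the earlier runs were made in a closed, stirred flask

- the set-up with the highest amount of left-handed product at the outlet or at the end, in percent of the left-handed substrate and right-handed substrate together put in ("none" if the first two lie within 2 percentage points) (alpha / eta / epsilon / delta / none)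
- amount of left-handed product at the outlet or at the end, in percent of the left-handed substrate and right-handed substrate together put in, alpha
- amount of left-handed product at the outlet or at the end, in percent of the left-handed substrate and right-handed substrate together put in, eta
- amount of left-handed product at the outlet or at the end, in percent of the left-handed substrate and right-handed substrate together put in, epsilon
- amount of left-handed product at the outlet or at the end, in percent of the left-handed substrate and right-handed substrate together put in, delta

I read the last row of each run table. In the north-west run the left-handed substrate had lost 17 percentage points of the combined charge, yet the left-handed product stood at 24.4%, higher than that loss. So I read right-handed substrate as inverting and feeding it, and I took the two substrates as equal. The 9.8 points of the north-west charge that substrates and left-handed product did not account for I took as right-handed product.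

That gave my carried quantity, the coupled share of partner: the fraction of charged coupling partner that ended in either product, counting one partner per coupled substrate. It was 34.2% in the north-west row. The north row gave 21.1% and the south row 50.0%, so the share was higher with more substrate per partner. The left-handed share of coupled material read 0.713 in the north-west row, above the zero. The left-handed product is therefore that share, times the coupled share, times [coupling partner] over the summed substrate charge.

I read the stall as partner lost to a competing path. I put alpha and delta near the north-west plateau, and, if that loss is steeper than first order in partner, eta and epsilon above them, since both keep [coupling partner] thin. The forecast put eta and epsilon below alpha and delta, not above them: alpha 24%, eta 19.5%, epsilon 10%, delta 24%, best none. Its ground was this: “So the catalyst dies, with a time constant of about 14, 12 and 8 min, not the substrate running out.”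

The simulation gave alpha 23.7%, eta 31.8%, epsilon 38.0%, delta 23.7%, best epsilon.

    coupling partner + catalyst + left-handed substrate → catalyst + left-handed product (k = 7.64 L² mol⁻² min⁻¹)
    coupling partner + catalyst + right-handed substrate → catalyst + right-handed product (k = 3.43 L² mol⁻² min⁻¹)
    left-handed substrate ⇌ right-handed substrate (k = 0.0908 min⁻¹)
    coupling partner → decomposition product (k = 1.91 × 10⁻⁴ min⁻¹)
    2 coupling partner → self-condensation product (k = 0.368 L mol⁻¹ min⁻¹)

At 2.00 h alpha held catalyst at 100% and coupling partner, the limiting reagent, at 0.0623% of its charge. At that time epsilon's coupled share stood at 55.5%, higher than the north-west reading. The neighbouring flask is delta with 1.0 M of coupling partner, so its left-handed substrate per partner is 0.200, against 0.250 in the north run. Taking the north row's coupled share and its left-handed share 0.671, I reckoned 35.4% of left-handed product for the neighbouring flask. The neighbouring flask's coupled share came out at 19.0%, lower than the north row's, and its left-handed product at 31.9%.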